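**Plan**
- Retrosynthesis: the three phenol O–H bonds (as MOM ethers) and the aryl–prenyl bond are cut first. The pyranone ring is then cut at both bonds to the phloroglucinol ring, O1–C8a and C4–C4a.
- Enabling feature: the heterocycle is a β-aryloxy ketone whose O1 and C4 sit on the ortho pair C8a/C4a of the A ring. O1–C2–C3–C4 is therefore a 4-aryl-oxetan-2-one, and C4a–C8a is an aryne whose regiochemistry is set by the 5-oxygen next to C4a.
- Forward order: B-ring aldehyde → β-keto ester → (S)-β-hydroxy acid → (S)-β-lactone; phloroglucinol → silylaryl triflate. Aryne insertion into the lactone O–C(=O) bond then expands the four-membered ring by two atoms to the chromanone. Prenylation and MOM removal finish the route.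
- Stereochemistry: C2 (S) is set by a Noyori–Ikariya transfer hydrogenation and carried through lactonisation and ring expansion with retention, because the C2–O bond is never broken.

Key step: step 11

Remark: the single stereocentre of the target (C2) is (S); 3-bromo-4,5-dihydroxybenzaldehyde and phloroglucinol are taken as purchasable.

**Route**

Step 1
Reactants: 1 3-bromo-4,5-dihydroxybenzaldehyde
Product: 2 3-bromo-5-hydroxy-4-methoxybenzaldehyde
Conditions: MeI (1.05 equiv), Li2CO3 (1.1 equiv), DMF, 40 °C
Reagents that add atoms: iodomethane, CI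
Why: Williamson etherification; the 4-OH is para to the formyl group and ortho to bromine, so it is the more acidic phenol and should be deprotonated and methylated selectively by the weak base.

Step 2
Reactants: 2 3-bromo-5-hydroxy-4-methoxybenzaldehyde
Product: 3 3-bromo-4-methoxy-5-(methoxymethoxy)benzaldehyde
Conditions: MOMCl, i-Pr2NEt, CH2Cl2, 0 °C → rt
Reagents that add atoms: chloromethyl methyl ether, COCCl
Why: standard MOM protection of the remaining phenol (O-alkylation), needed because a free phenol would add to the aryne in step 11.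

Step 3
Reactants: 3 3-bromo-4-methoxy-5-(methoxymethoxy)benzaldehyde
Product: 4 ethyl 3-[3-bromo-4-methoxy-5-(methoxymethoxy)phenyl]-3-oxopropanoate
Conditions: N2CHCO2Et (1.2 equiv), SnCl2 (10 mol%), CH2Cl2, rt
Reagents that add atoms: ethyl diazoacetate, CCOC(=O)C=[N+]=[N-]
Why: Roskamp homologation; the Lewis-acid-activated aldehyde adds the diazo carbon and a 1,2-hydride shift with loss of N2 gives the β-keto ester, the bromo substituent lowering the competing aryl migration.

Step 4
Reactants: 4 ethyl 3-[3-bromo-4-methoxy-5-(methoxymethoxy)phenyl]-3-oxopropanoate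
Product: 5 ethyl (3S)-3-[3-bromo-4-methoxy-5-(methoxymethoxy)phenyl]-3-hydroxypropanoate
Conditions: RuCl[(S,S)-TsDPEN](p-cymene) (1 mol%), HCO2H–Et3N (5:2), DMF, 30 °C
Reagents that add atoms: none
Why: Noyori–Ikariya asymmetric transfer hydrogenation; the (S,S)-catalyst delivers hydride to the ketone face fixed by the CH/π contact between the aryl group and the η6-arene, which should give the (S)-carbinol as with acetophenone (aryl ranks above CH2), leaving the ester and C–Br bond untouched.

Step 5
Reactants: 5 ethyl (3S)-3-[3-bromo-4-methoxy-5-(methoxymethoxy)phenyl]-3-hydroxypropanoate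
Product: 6 (3S)-3-[3-bromo-4-methoxy-5-(methoxymethoxy)phenyl]-3-hydroxypropanoic acid
Conditions: LiOH·H2O, THF–H2O (3:1), 0 °C; then 1 M HCl to pH 3–4 at 0 °C
Reagents that add atoms: lithium hydroxide, [Li+].[OH-]
Why: ester saponification at a temperature low enough to avoid retro-aldol cleavage; the stereocentre is not involved.

Step 6
Reactants: 6 (3S)-3-[3-bromo-4-methoxy-5-(methoxymethoxy)phenyl]-3-hydroxypropanoic acid
Product: 8 (4S)-4-[3-bromo-4-methoxy-5-(methoxymethoxy)phenyl]oxetan-2-one, via mixed carboxylic benzenesulfonic anhydride 7 (not isolated)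
Conditions: PhSO2Cl (2 equiv), pyridine, 0 °C, 16 h
Reagents that add atoms: benzenesulfonyl chloride, O=S(=O)(Cl)c1ccccc1 (its atoms stay in 7 only)
Why: Adam β-lactonisation; the carboxyl group is activated as the mixed sulfonic anhydride and acylates the β-hydroxyl (4-exo-trig), so the C–O bond at the stereocentre is untouched and (S) is retained.

Step 7
Reactants: 9 phloroglucinol (benzene-1,3,5-triol)
Product: 10 3,5-bis(methoxymethoxy)phenol
Conditions: MOMCl (2.0 equiv), i-Pr2NEt (2.2 equiv), DMF, 0 °C → rt; chromatography
Reagents that add atoms: chloromethyl methyl ether, COCCl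
Why: statistical bis-O-alkylation of the C3-symmetric triol, in which every bis-ether is the same compound; the mono- and tris-ethers are separated.

Step 8
Reactants: 10 3,5-bis(methoxymethoxy)phenol
Product: 11 3,5-bis(methoxymethoxy)phenyl N-isopropylcarbamate
Conditions: i-PrNCO (1.2 equiv), Et3N (cat.), CH2Cl2, rt
Reagents that add atoms: isopropyl isocyanate, CC(C)N=C=O
Why: addition of the phenol to the isocyanate gives a carbamate that directs ortho-metalation and can be removed later under mild conditions.

Step 9
Reactants: 11 3,5-bis(methoxymethoxy)phenyl N-isopropylcarbamate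
Product: 15 3,5-bis(methoxymethoxy)-2-(trimethylsilyl)phenyl N-isopropylcarbamate, via N-silyl carbamate 12 (not isolated), via ortho-lithiated N-silyl carbamate 13 (not isolated), via N,C-disilyl carbamate 14 (not isolated)
Conditions: TMSOTf, TMEDA, Et2O, 0 °C → rt; then n-BuLi, TMEDA, −78 °C; TMSCl, −78 °C → rt; aq. NaHSO4
Reagents that add atoms: trimethylsilyl trifluoromethanesulfonate, C[Si](C)(C)OS(=O)(=O)C(F)(F)F (N-silyl group of 12 to 14 only); n-butyllithium, [Li]CCCC (lithium of 13 only); chlorotrimethylsilane, C[Si](C)(C)Cl
Why: Snieckus-type directed ortho-metalation of the in situ N-silylated carbamate; lithiation should occur at the position flanked by the carbamate (the stronger director) and one OMOM group, the aryllithium is C-silylated, and aqueous work-up removes the N-silyl group.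

Step 10
Reactants: 15 3,5-bis(methoxymethoxy)-2-(trimethylsilyl)phenyl N-isopropylcarbamate
Product: 17 3,5-bis(methoxymethoxy)-2-(trimethylsilyl)phenyl trifluoromethanesulfonate, via 3,5-bis(methoxymethoxy)-2-(trimethylsilyl)phenol 16 (not isolated)
Conditions: DBU, Et2NH, MeCN, 40 °C; then PhNTf2, rt
Reagents that add atoms: N-phenylbis(trifluoromethanesulfonimide), O=S(=O)(N(c1ccccc1)S(=O)(=O)C(F)(F)F)C(F)(F)F
Why: base-induced elimination of the carbamate to the isocyanate (trapped by diethylamine as the urea) frees the phenoxide, which is sulfonylated in the same flask to give the Kobayashi-type aryne precursor.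

Step 11
Reactants: 8 (4S)-4-[3-bromo-4-methoxy-5-(methoxymethoxy)phenyl]oxetan-2-one; 17 3,5-bis(methoxymethoxy)-2-(trimethylsilyl)phenyl trifluoromethanesulfonate
Product: 19 (2S)-2-[3-bromo-4-methoxy-5-(methoxymethoxy)phenyl]-5,7-bis(methoxymethoxy)chroman-4-one, via 3,5-bis(methoxymethoxy)benzyne 18 (not isolated)
Conditions: 8 (1.0 equiv), 17 (1.5 equiv, slow addition), Bu4N[Ph3SiF2] (TBAT, 2.0 equiv), toluene–MeCN (3:1), 25 °C
Reagents that add atoms: none
Why: Proposed new method: fluoride-induced 1,2-elimination of 17 gives benzyne 18, whose carbon remote from the flanking OMOM group (future C8a) is attacked by the ring oxygen of the strained oxetanone; the aryl anion thus arises next to that OMOM group (future C4a), adds to the neighbouring acyl carbon, and the acyl–oxygen bond breaks, inserting both aryne carbons into the O–C(=O) bond with release of about 23 kcal/mol of lactone strain. The closest known reaction type is aryne σ-insertion into the N–C(=O) bond of cyclic ureas and amides (a two-atom ring expansion) and into the O–C(=O) bond of carboxylic acids to give o-hydroxyaryl ketones; an ester-type oxygen as the nucleophile is the untested element and is argued from the weakened ester resonance and exposed lone pairs of the four-membered lactone. The six-membered ring is closed by addition of the aryl anion to the carbonyl carbon across the oxonium oxygen (4-exo-trig to a fused benzoxete that opens at once at the shared C–O bond), so the ring grows from four to six atoms without an open-chain stage. C2 is not formed here: the O–C2 bond of 8 stays intact on the insertion path, so (S)-8 should give (S)-19 with retention, whereas a start at the carbonyl oxygen could reach 19 only by benzylic ionisation at C2 (an SN2 closure would be endocyclic in a six-membered transition state) and would show as loss of optical purity. The step needs aryne regioselectivity, secured by the inductive effect of the adjacent OMOM group that places the anion next to it, and insertion must outrun ionisation or decarboxylation of the lactone, which the bromoaryl group with its 4-methoxy group twisted out of conjugation by two ortho neighbours should secure. The prenyl group is introduced only afterwards because an alkene with allylic C–H bonds would undergo the aryne ene reaction.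

Step 12
Reactants: 19 (2S)-2-[3-bromo-4-methoxy-5-(methoxymethoxy)phenyl]-5,7-bis(methoxymethoxy)chroman-4-one
Product: 20 (2S)-2-[4-methoxy-3-(methoxymethoxy)-5-(3-methylbut-2-en-1-yl)phenyl]-5,7-bis(methoxymethoxy)chroman-4-one
Conditions: prenylSnBu3 (1.5 equiv), Pd(PPh3)4 (10 mol%), DMF, 90 °C
Reagents that add atoms: tributyl(3-methylbut-2-en-1-yl)stannane, CCCC[Sn](CCCC)(CCCC)CC=C(C)C
Why: Stille cross-coupling under neutral conditions, which should spare the base-sensitive flavanone stereocentre; reductive elimination at the less hindered terminus of the prenyl–palladium species should give the linear prenyl arene.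

Step 13
Reactants: 20 (2S)-2-[4-methoxy-3-(methoxymethoxy)-5-(3-methylbut-2-en-1-yl)phenyl]-5,7-bis(methoxymethoxy)chroman-4-one
Product: 21 (2S)-5,7-dihydroxy-2-[3-hydroxy-4-methoxy-5-(3-methylbut-2-en-1-yl)phenyl]chroman-4-one
Conditions: 3 M aq. HCl, MeOH, 45 °C
Reagents that add atoms: none
Why: acid-catalysed acetal exchange with methanol removes the three MOM ethers; the prenyl group has no ortho hydroxyl for chroman formation and these conditions should not open the flavanone ring, so C2 is kept.

**Compound list**
1 | 3-bromo-4,5-dihydroxybenzaldehyde | O=Cc1cc(O)c(O)c(Br)c1 | starting material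
2 | 3-bromo-5-hydroxy-4-methoxybenzaldehyde | COc1c(O)cc(C=O)cc1Br | intermediate
3 | 3-bromo-4-methoxy-5-(methoxymethoxy)benzaldehyde | COCOc1cc(C=O)cc(Br)c1OC | intermediate
4 | ethyl 3-[3-bromo-4-methoxy-5-(methoxymethoxy)phenyl]-3-oxopropanoate | CCOC(=O)CC(=O)c1cc(Br)c(OC)c(OCOC)c1 | intermediate
5 | ethyl (3S)-3-[3-bromo-4-methoxy-5-(methoxymethoxy)phenyl]-3-hydroxypropanoate | CCOC(=O)C[C@H](O)c1cc(Br)c(OC)c(OCOC)c1 | intermediate
6 | (3S)-3-[3-bromo-4-methoxy-5-(methoxymethoxy)phenyl]-3-hydroxypropanoic acid | OC(=O)C[C@H](O)c1cc(Br)c(OC)c(OCOC)c1 | intermediate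
7 | (3S)-3-[3-bromo-4-methoxy-5-(methoxymethoxy)phenyl]-3-hydroxypropanoic benzenesulfonic anhydride | O=C(C[C@H](O)c1cc(Br)c(OC)c(OCOC)c1)OS(=O)(=O)c1ccccc1 | intermediate
8 | (4S)-4-[3-bromo-4-methoxy-5-(methoxymethoxy)phenyl]oxetan-2-one | O=C1C[C@@H](c2cc(Br)c(OC)c(OCOC)c2)O1 | intermediate
9 | phloroglucinol | Oc1cc(O)cc(O)c1 | starting material
10 | 3,5-bis(methoxymethoxy)phenol | COCOc1cc(O)cc(OCOC)c1 | intermediate
11 | 3,5-bis(methoxymethoxy)phenyl N-isopropylcarbamate | CC(C)NC(=O)Oc1cc(OCOC)cc(OCOC)c1 | intermediate
12 | 3,5-bis(methoxymethoxy)phenyl N-isopropyl-N-(trimethylsilyl)carbamate | CC(C)N(C(=O)Oc1cc(OCOC)cc(OCOC)c1)[Si](C)(C)C | intermediate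
13 | 2-lithio-3,5-bis(methoxymethoxy)phenyl N-isopropyl-N-(trimethylsilyl)carbamate | CC(C)N(C(=O)Oc1cc(OCOC)cc(OCOC)c1[Li])[Si](C)(C)C | intermediate
14 | 3,5-bis(methoxymethoxy)-2-(trimethylsilyl)phenyl N-isopropyl-N-(trimethylsilyl)carbamate | CC(C)N(C(=O)Oc1cc(OCOC)cc(OCOC)c1[Si](C)(C)C)[Si](C)(C)C | intermediate
15 | 3,5-bis(methoxymethoxy)-2-(trimethylsilyl)phenyl N-isopropylcarbamate | CC(C)NC(=O)Oc1cc(OCOC)cc(OCOC)c1[Si](C)(C)C | intermediate
16 | 3,5-bis(methoxymethoxy)-2-(trimethylsilyl)phenol | COCOc1cc(O)c([Si](C)(C)C)c(OCOC)c1 | intermediate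
17 | 3,5-bis(methoxymethoxy)-2-(trimethylsilyl)phenyl trifluoromethanesulfonate | COCOc1cc(OCOC)c([Si](C)(C)C)c(OS(=O)(=O)C(F)(F)F)c1 | intermediate
18 | 3,5-bis(methoxymethoxy)benzyne | COCOC1=CC(OCOC)=CC#C1 | intermediate
19 | (2S)-2-[3-bromo-4-methoxy-5-(methoxymethoxy)phenyl]-5,7-bis(methoxymethoxy)chroman-4-one | COc1c(OCOC)cc([C@@H]2CC(=O)c3c(OCOC)cc(OCOC)cc3O2)cc1Br | intermediate
20 | (2S)-2-[4-methoxy-3-(methoxymethoxy)-5-(3-methylbut-2-en-1-yl)phenyl]-5,7-bis(methoxymethoxy)chroman-4-one | COc1c(OCOC)cc([C@@H]2CC(=O)c3c(OCOC)cc(OCOC)cc3O2)cc1CC=C(C)C | intermediate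
21 | (2S)-5,7-dihydroxy-2-[3-hydroxy-4-methoxy-5-(3-methylbut-2-en-1-yl)phenyl]chroman-4-one | COc1c(O)cc([C@@H]2CC(=O)c3c(O)cc(O)cc3O2)cc1CC=C(C)C | target

**Summary**
Total steps: 13. Longest linear sequence: 9 steps (steps 1–6, 11, 12, 13).

**Steps most likely to fail**

1. Step 11 (proposed new method). The weakly nucleophilic ring oxygen may capture the aryne too slowly, so that aryne self-condensation, attack through the lactone carbonyl oxygen, or fluoride opening of the lactone take over. Benzylic ionisation could cause loss of CO2 or of optical purity, and base could open the product to the chalcone and racemise it. The fallback uses known chemistry and forms the two ring bonds in separate steps; it sets out from 4 and comes back at 19. Keto ester 4 is reduced with the enantiomeric (R,R)-TsDPEN ruthenium catalyst to ethyl (3R)-3-[3-bromo-4-methoxy-5-(methoxymethoxy)phenyl]-3-hydroxypropanoate F1. A Mitsunobu etherification with phenol 10 (DIAD, PPh3, toluene, 0 °C) should invert the carbinol centre to give ethyl (3S)-3-[3,5-bis(methoxymethoxy)phenoxy]-3-[3-bromo-4-methoxy-5-(methoxymethoxy)phenyl]propanoate F2. Saponification (LiOH, THF–H2O) gives (3S)-3-[3,5-bis(methoxymethoxy)phenoxy]-3-[3-bromo-4-methoxy-5-(methoxymethoxy)phenyl]propanoic acid F3. Intramolecular Friedel–Crafts acylation ((CF3CO)2O, CH2Cl2, 0 °C) at either of the two equivalent positions ortho to the ether oxygen closes the chromanone 19.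

2. Step 9. Lithiation may occur between the two MOM ethers instead of next to the carbamate, a MOM ether may be lost to the silyl triflate, or the carbamoyl group may undergo an anionic ortho-Fries shift on warming. The fallback replaces directed metalation by a halogen-based retro-Brook sequence; it sets out from 10 and comes back at 17. Ortho-selective bromination (NBS, cat. i-Pr2NH, CH2Cl2, −78 °C) should give 2-bromo-3,5-bis(methoxymethoxy)phenol F4. O-Silylation with hexamethyldisilazane gives [2-bromo-3,5-bis(methoxymethoxy)phenoxy]trimethylsilane F5. Bromine–lithium exchange (n-BuLi, THF, −78 °C) triggers the 1,3 O→C silyl shift to the lithium salt of 16, which is trapped with Tf2O to give 17.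

3. Step 12. The prenyl group may be transferred through its γ-carbon to give the reverse-prenyl isomer, the double bond may isomerise, and the hindered, electron-rich C–Br bond may undergo oxidative addition slowly at a temperature the flavanone tolerates. The fallback builds the side chain in two stages; it sets out from 19 and comes back at 20. Stille allylation (allylSnBu3, Pd(PPh3)4, DMF, 80 °C), which has no α/γ ambiguity, gives (2S)-2-[3-allyl-4-methoxy-5-(methoxymethoxy)phenyl]-5,7-bis(methoxymethoxy)chroman-4-one F6. Olefin cross-metathesis with 2-methyl-2-butene (second-generation Grubbs catalyst, CH2Cl2, 40 °C) converts the terminal alkene into the prenyl group of 20.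

**Further compounds**
F1 | step 11 | ethyl (3R)-3-[3-bromo-4-methoxy-5-(methoxymethoxy)phenyl]-3-hydroxypropanoate | CCOC(=O)C[C@@H](O)c1cc(Br)c(OC)c(OCOC)c1
F2 | step 11 | ethyl (3S)-3-[3,5-bis(methoxymethoxy)phenoxy]-3-[3-bromo-4-methoxy-5-(methoxymethoxy)phenyl]propanoate | CCOC(=O)C[C@H](Oc1cc(OCOC)cc(OCOC)c1)c1cc(Br)c(OC)c(OCOC)c1
F3 | step 11 | (3S)-3-[3,5-bis(methoxymethoxy)phenoxy]-3-[3-bromo-4-methoxy-5-(methoxymethoxy)phenyl]propanoic acid | OC(=O)C[C@H](Oc1cc(OCOC)cc(OCOC)c1)c1cc(Br)c(OC)c(OCOC)c1
F4 | step 9 | 2-bromo-3,5-bis(methoxymethoxy)phenol | COCOc1cc(O)c(Br)c(OCOC)c1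
F5 | step 9 | [2-bromo-3,5-bis(methoxymethoxy)phenoxy]trimethylsilane | COCOc1cc(O[Si](C)(C)C)c(Br)c(OCOC)c1
F6 | step 12 | (2S)-2-[3-allyl-4-methoxy-5-(methoxymethoxy)phenyl]-5,7-bis(methoxymethoxy)chroman-4-one | COc1c(OCOC)cc([C@@H]2CC(=O)c3c(OCOC)cc(OCOC)cc3O2)cc1CC=C
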